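The runs are simulated for an exercise; noise was put on by code.

At early times the south-east run loses substrate with a half-life of 3.43 h, reckoned from the 29.7% left at 6.00 h, and target climbs steeply to 7.5% by 2.00 h. The north run reads 29.4% of substrate at 6.00 h, so in percent the two charges coincide within the scatter; we read the curves as pseudo-first-order in substrate and carry them over to the flask.

| setting | south-east | north | flask |
|---|---|---|---|
| substrate | 0.40 M | 0.60 M | 0.80 M |
| reagent in the second phase | 2.4 M | 2.4 M | 2.40 M |
| remark | run made earlier | run made earlier |  |
| time |  |  | 2.0 d |
| volume of the second phase over the first |  |  | 1.0 |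

| run | time / h | target / % | substrate / % |
|---|---|---|---|
| south-east | 2.00 | 7.5 | 64.1 |
| south-east | 6.00 | 13.2 | 29.7 |
| south-east | 10.0 | 15.2 | 15.0 |
| south-east | 15.0 | 17.2 | 7.3 |
| south-east | 20.0 | 16.3 | 6.7 |
| south-east | 30.0 | 14.5 | 5.3 |
| north | 2.50 | 5.8 | 58.2 |
| north | 4.00 | 11.8 | 44.4 |
| north | 6.00 | 13.0 | 29.4 |
| north | 10.0 | 14.9 | 15.2 |
| north | 20.0 | 15.1 | 7.9 |
| north | 30.0 | 14.0 | 4.3 |

(standard deviation of a reading: 1 percentage point)

- in the second phase: reagent in the second phase; everything else is in the first
- charges count per volume of the first phase; a concentration in a rate is the amount of a species over the volume of its own phase; every rate counts per litre of the first phase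
- the numbers in the tables scatter with a standard deviation of 1 percentage point
- steps under discussion: reagent in the reaction phase <-> reagent in the second phase; substrate + reagent in the reaction phase <-> target; reagent in the reaction phase + target -> over-reacted product; substrate <-> dormant form
- the earlier runs hold the two phases in the same ratio of volumes as the flask asked about

* how much target there is at 2.0 d, in percent of the substrate charged
* the change that raises the amount of target at 2.0 d, in percent of the substrate charged most ("none" if none brings more than 2 percentage points) (ash / cedar / none)
* amount of target at 2.0 d, in percent of the substrate charged, after cedar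

The knee comes near 15.0 h, where the south-east run reads its peak of 17.2% and substrate flattens at 7.3%. Beyond it target fades, so we reckon the time in which late target halves from the mean of both runs, 15.7% at 20.0 h and 14.3% at 30.0 h:

fade half-life = 71.5 h

target at 2.0 d = 14.3% × exp(−ln 2 × 18.0 h / 71.5 h) = 12.0%

We expect cedar to shorten the fade half-life, and so we look for no gain above 2 percentage points from it; no run varies the transfer coefficient, so for ash we can only judge, and we expect no such gain there either.

The forecast gives 12.5% (10% to 15%), none as the best change and 10.5% after cedar (7% to 16%), holding that “neither change helps”.

The flask gives 11.5%, with none as the best change: ash shifts target by 0.094 points, and cedar by −2.5 points, to 9.09%. In the flask at 2.00 d target is made at 0.611 of the rate at which it is used up, each step taken net. Carried on from 11.5% to 4.00 d, the fade half-life gives 7.22%, less than the flask's 8.60%, so over that stretch target in the flask fades more slowly than the half-life read from the runs.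

    reagent in the reaction phase ⇌ reagent in the second phase, rate k1*([reagent in the reaction phase] - [reagent in the second phase]/K1) per volume of the first phase (partition coefficient = 0.560, kL = 1.50 h⁻¹)
    substrate + reagent in the reaction phase ⇌ target (K = 7.20 M⁻¹, k = 0.0300 M⁻¹ h⁻¹)
    reagent in the reaction phase + target → over-reacted product (k = 0.0160 M⁻¹ h⁻¹)
    substrate ⇌ dormant form (K = 12.0, k = 0.170 h⁻¹)

The same flask left until 20 h, reckoned back from 11.5% with the fade half-life, should hold 15.1% of target; the computed result is 15.1%.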